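The grey run stood at 8.3% product after 20.0 h, a rise of 0.9 percentage points since 10.0 h against a scatter of 0.5 points, and the balance of the substrate, the reagent charged in the smaller amount, showed 92.0% still there, so I looked for what had stopped it elsewhere.

- grey: substrate 0.025 M; coupling partner 1.3 equiv; free catalyst 2.5 mol%; run made earlier
- flask: substrate 0.050 M; coupling partner 1.30 equiv; free catalyst 2.5 mol%; time 2.5 d

grey run (percent of the substrate charged)

| time / h | product / % | substrate / % |
|---|---|---|
| 1.33 | 2.3 | 98.0 |
| 2.50 | 2.2 | 95.8 |
| 4.00 | 4.3 | 95.4 |
| 6.00 | 5.3 | 94.7 |
| 10.0 | 7.4 | 92.0 |
| 20.0 | 8.3 | 92.0 |

(each reading ± 0.5 percentage points)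

- steps that have been proposed: catalyst intermediate A -> catalyst intermediate B; coupling partner + free catalyst -> catalyst intermediate A; catalyst intermediate C -> released group + catalyst intermediate D; coupling partner -> decomposed reagent; catalyst intermediate D <-> free catalyst + product; substrate + catalyst intermediate B -> catalyst intermediate C
- no earlier run changes the charge of free catalyst; that part of a forecast is a guess

- concentration of product at 2.5 d, in M
- concentration of substrate at 2.5 d, in M

I first suspected that product held the catalyst as catalyst intermediate D, but a rise with the root of time would have carried the 7.4% at 10.0 h to 10.5% at 20.0 h, more than the reading. So I took the coupling partner, though charged in excess, as the true limiting reagent, split between binding free catalyst and decomposing, and I carried the partner's useful share, the product formed per partner charged, 6.38%. That share, held at its grey value, gave 0.00415 M for the new flask. But if decomposition is first order and capture scales with catalyst concentration, which the new flask has at twice the grey value, the share should double, and I reckoned 0.00830 M. The longer time added nothing to this reckoning, which counts partner charged and not hours. My remaining doubt was that more product holds more catalyst, so I treated 0.00830 M as an upper figure.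

The forecast gave 0.0082 M product and 0.0415 M substrate, “allowing a little held on catalyst”.

The flask gave 0.00607 M product and 0.0437 M substrate at 2.5 d.

    catalyst intermediate A → catalyst intermediate B (k = 86.0 h⁻¹)
    coupling partner + free catalyst → catalyst intermediate A (k = 32.0 L mol⁻¹ h⁻¹)
    catalyst intermediate C → released group + catalyst intermediate D (k = 6.70 h⁻¹)
    coupling partner → decomposed reagent (k = 0.240 h⁻¹)
    catalyst intermediate D ⇌ free catalyst + product (K = 0.0210 M, k = 4.00 h⁻¹)
    substrate + catalyst intermediate B → catalyst intermediate C (k = 520 L mol⁻¹ h⁻¹)

In the flask at that time 0% of the coupling partner stood unbound, less than the 87% of substrate, and 22.4% of the catalyst stood as catalyst intermediate D. The flask's share was 9.33%, which is 1.46 times the 6.38% read from the grey run. Multiplying that flask's share by the catalyst charge of the neighbour flask, 1.68 times the flask's, and by the free catalyst at the asked time, 69.9% there against 77.6% in the flask, I reckoned a share of 14.1%, or 0.00919 M product, for the neighbour flask with 4.2 mol% free catalyst, which stood at 0.00902 M.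

(The readings were generated by integration with made-up constants; scatter was added.)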